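## Analysis of the target

The target 19 is (13R)-8β-acetoxy-9α,13;15,16-diepoxylabd-14-en-7-one (labdane numbering is used throughout). It has a trans-decalin (rings A and B), an oxolane (ring C: O, C9, C11, C12, C13) spiro-fused at C9, and a 2,3-dihydrofuran (ring D: C13, C14=C15, O, C16) spiro-fused at C13. There are five stereocentres: C5 and C10 of the decalin, and three fully substituted, oxygen-bearing carbons C8, C9 and C13. The C8 acetate is β and axial, on the face of the C10 methyl; the C9 ether oxygen is α and axial, so the two C–O bonds are trans-diaxial. C13 is tied to the decalin only through ring C. The ring D enol ether is allylic to the tertiary C13–O9 bond, so acid can ionise that bond and aromatise ring D to a furan with loss of ring C. The tertiary α-acetoxy ketone is open to acyl migration or solvolysis once a neighbouring hydroxyl or strong base is present. The difficulty is placing an oxygen on the hindered β face of the tertiary C8, next to the neopentyl, fully substituted C9, and controlling the remote quaternary C13. The strategy rests on two features: the anti O8/O9 pair is what anti opening of an 8α,9α-epoxide leaves behind, with the C7 oxygen (the later ketone) placed to deliver the C8 oxygen; and C13 is a tertiary ether carbon flanked by two oxygenated one-carbon arms (C14, C16), which is the substituted end of a 2,2-disubstituted epoxide.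

## Retrosynthetic reasoning

**Ring D.** The O–C15 bond of the enol ether in 19 is cut to give the 1-alkyn-4-ol 18. The forward reaction is an endo cycloisomerisation through a metal vinylidene in an amine medium. Ring D is closed last and without acid because the enol ether makes the C13–O9 bond allylic and acid-labile. Alcohol 18 comes from silyl ether 17, and the C14≡C15 bond of 17 from a one-carbon homologation of aldehyde 16.

**Oxidation levels.** Keto aldehyde 16 comes from diol 15 by oxidising the C7 carbinol and the C14 carbinol together. Both hydroxyls are set free by the key step, and oxidising C7 at once removes the only hydroxyl to which the C8 acetyl could migrate.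

**Key disconnection.** In 15 the C8–O(acetate) bond and the C13–O9 bond are cut, leading to bis-epoxide 12. The acetyl group of 15 is the original C7 acetate of 12, moved by one oxygen. This is the place to cut because an external nucleophile would not attack the tertiary, β-shielded C8, whereas a tethered acetate on C7 can reach it through a five-membered ring in the diaxial mode. The forward reaction forms ring C and sets C8 and C13 in one operation. It has to open the ring epoxide at C8 and not C9, open the side-chain epoxide at C13 with inversion, and outrun 1,2-shifts of both epoxides.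

**The two epoxides.** The 8α,9α-epoxide of 12 comes from alkene 11 by attack on the α face, away from the C10 methyl and the C7 acetate. Silyl ether 11 comes from epoxy alcohol 10, and 10 from allylic alcohol 9 by Sharpless asymmetric epoxidation, which sets C13 by reagent control. The side chain is epoxidised first, while its allylic hydroxyl is free. The ring alkene is epoxidised afterwards, once C7 carries an acetate and no free hydroxyl that could direct the oxidant to the β face.

**C12–C13 bond.** Dienol 9 is cut between C12 and C13 into the alkylzinc reagent 8 (from iodide 6) and the three-carbon vinyl bromide 7. This divides the molecule into the terpenoid part, which the chiral pool supplies with C5 and C10 in place, and a commercial fragment that brings the 1,1-disubstituted allylic alcohol needed for the Sharpless step.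

**Ring B oxygenation and the start.** Iodide 6 comes from iodo alcohol 5 by acetylation, 5 from diol 4 by selective iodination of the primary alcohol, and 4 from keto ester 3 by hydride reduction of both carbonyl groups. The C7 oxygen is introduced at the stage of ester 2, where C11 is deactivated as the α-carbon of the ester and C7 is the only reactive allylic methylene. Ester 2 comes from (+)-sclareolide 1 by acid methanolysis and dehydration.

## Alternatives that were turned down

**Alternative 1:** The lactone C15–O bond of ring D is disconnected, so that ring D arises by oxygen insertion into the spiro-cyclobutanone A1. In the forward step, aqueous H2O2 and the chiral phosphoric acid (R)-3,3'-bis(2,4,6-triisopropylphenyl)-1,1'-binaphthyl-2,2'-diyl hydrogen phosphate expand A1 to the γ-lactone A2 and create C13 by choosing one of two methylene arms.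
- For: the step is catalytic, C13 is made late from a precursor without that stereocentre, and A2 is only a reduction and a dehydration away from the ring D enol ether. On ring D economy this is stronger than the chosen route, which spends three steps after 16.
- Against: the two migrating methylenes are electronically identical, and the catalyst must tell them apart next to the spiro centre C9, a matched or mismatched case that cannot be predicted. A2 also still carries an 8(17)-alkene, so the C7 ketone and the tertiary 8β-acetate must be added afterwards, and additions to C8 come from the α face. The hardest stereocentre is therefore postponed.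
- Comparison: the chosen route sets C8, C9 and C13 together in step 10 and fixes C13 by a Sharpless epoxidation of predictable sense.

**Alternative 2:** The C9–O bond is disconnected. In the forward step, PhI(OAc)2 and I2 under visible light turn the tertiary alcohol A3 into a C13 alkoxyl radical, which abstracts the C9 hydrogen through a six-membered transition state; oxidative C–O closure then gives A4.
- For: C9 needs no prior oxidation, so a 9-H labdane from the chiral pool can be used directly; on that point it is stronger than the chosen route, which needs the Δ8 alkene and its epoxide. C13 is set earlier in an open-chain fragment.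
- Against: the alkoxyl radical is flanked by an ester and can fragment by β-scission instead. The C9 radical is allylic and delocalised towards C7, so closure, iodination or diene formation at the wrong terminus are possible. The face of C–O closure at the planar C9 is decided only by sterics. Ring B ends as a Δ7 alkene, so the 8β oxygen anti to O9 still has to be made, which would need an epoxide-opening sequence of the kind used here.
- Comparison: the chosen route replaces a radical step with an ionic, stereospecific anti opening that fixes the C8/C9 relationship by mechanism.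

**Alternative 3:** Both C–O bonds of ring C and the C8–O and C16–O bonds are disconnected together, leading to the 1,5-diene A5. In the forward step KMnO4 adds to the acrylate alkene, and the manganate ester adds across the ring alkene to give the oxolane diol A6.
- For: four C–O bonds, ring C, C9 and C13 arise in one step, and the cis relationship across the oxolane that the mechanism imposes is the one the target needs. In bond count and stereospecificity it is stronger than the chosen key step.
- Against: the ring alkene must lack C17 to give a secondary alcohol, so that carbon has to be removed from the terpene and put back. The C8 oxygen arrives α, syn to O9, while the target has it β. Correcting this needs oxidation to the ketone, methyl addition, acetylation of the tertiary alcohol and a separate oxidation at C7, about six further steps. The absolute sense at C9 and C13 rests on substrate control alone.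
- Comparison: the chosen route keeps every carbon of 1, places the C8 oxygen on the β face as the final acetate, and already has the C7 oxygen in place.

Key step: step 10

Assumption: D-(−)-diethyl tartrate is taken to epoxidise a 2-substituted allyl alcohol in the sense that gives the (R)-2-substituted glycidol, as it does with 2-methylallyl alcohol.

## Route

Step 1
Reactants: 1 (+)-sclareolide
Product: 2 methyl 13,14,15,16-tetranorlabd-8-en-12-oate
Conditions: H2SO4 (conc.), MeOH, 25 °C
Reagents that add atoms: methanol, CO
Why: Acid methanolysis of the lactone and E1 dehydration of the tertiary C8 alcohol; under these equilibrating conditions the tetrasubstituted Δ8 alkene should predominate and the minor Δ7 and exocyclic isomers are removed by chromatography; C5 and C10 are untouched.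

Step 2
Reactants: 2 methyl 13,14,15,16-tetranorlabd-8-en-12-oate
Product: 3 methyl 7-oxo-13,14,15,16-tetranorlabd-8-en-12-oate
Conditions: CrO3, 3,5-dimethylpyrazole, CH2Cl2, −20 °C
Reagents that add atoms: chromium trioxide, O=[Cr](=O)=O
Why: Allylic oxidation with the CrO3–3,5-dimethylpyrazole complex; C7 is the only allylic methylene that is not deactivated (C11 is α to the ester carbonyl, C17 is a methyl, C10 is quaternary), so the enone should form at C7.

Step 3
Reactants: 3 methyl 7-oxo-13,14,15,16-tetranorlabd-8-en-12-oate
Product: 4 13,14,15,16-tetranorlabd-8-ene-7β,12-diol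
Conditions: i-Bu2AlH (4 equiv), CH2Cl2, −78 → 0 °C
Reagents that add atoms: none
Why: 1,2-Reduction of the enone and reduction of the ester by the aluminium hydride; hydride should reach C7 from the α face, the axial trajectory away from the C10 methyl, and give the pseudo-equatorial 7β-alcohol.

Step 4
Reactants: 4 13,14,15,16-tetranorlabd-8-ene-7β,12-diol
Product: 5 12-iodo-13,14,15,16-tetranorlabd-8-en-7β-ol
Conditions: I2, PPh3, imidazole, CH2Cl2, −20 → 0 °C
Reagents that add atoms: iodine, II
Why: Garegg–Samuelsson (Appel-type) iodination; the unhindered primary C12 alcohol should be activated well before the secondary C7 alcohol, which is flanked by the tetrasubstituted alkene.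

Step 5
Reactants: 5 12-iodo-13,14,15,16-tetranorlabd-8-en-7β-ol
Product: 6 12-iodo-13,14,15,16-tetranorlabd-8-en-7β-yl acetate
Conditions: Ac2O, pyridine, DMAP (cat.), CH2Cl2, 0 → 25 °C
Reagents that add atoms: acetic anhydride, CC(=O)OC(C)=O
Why: DMAP-catalysed acylation of the secondary allylic alcohol; this acetate is the later neighbouring group and ends as the C8 acetate of the target.

Step 6
Reactants: 6 12-iodo-13,14,15,16-tetranorlabd-8-en-7β-yl acetate; 7 2-bromoallyl alcohol (2-bromoprop-2-en-1-ol)
Product: 9 7β-acetoxy-15-norlabda-8,13(14)-dien-16-ol, via alkylzinc iodide 8 (not isolated)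
Conditions: Zn dust, LiCl, THF, 40 °C; then 7, Pd(OAc)2 (2 mol %), SPhos (4 mol %), THF, 25 °C, slow addition of 8
Reagents that add atoms: none
Why: Zinc insertion into the primary iodide and Negishi sp3–sp2 coupling form the C12–C13 bond; alkylzinc halides are protonated by alcohols much more slowly than they transmetallate, so the free hydroxyl of 7 is tolerated under slow addition, and the hindered allylic acetate on a tetrasubstituted alkene should not ionise at 25 °C.

Step 7
Reactants: 9 7β-acetoxy-15-norlabda-8,13(14)-dien-16-ol
Product: 10 (13R)-7β-acetoxy-13,14-epoxy-15-norlabd-8-en-16-ol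
Conditions: Ti(OiPr)4 (10 mol %), D-(−)-diethyl tartrate (12 mol %), t-BuOOH, 4 Å MS, CH2Cl2, −20 °C
Reagents that add atoms: tert-butyl hydroperoxide, CC(C)(C)OO
Why: Sharpless asymmetric epoxidation of the 2-substituted allylic alcohol; the tartrate enantiomer fixes the face and so sets C13 by reagent control, and the ring alkene, which is not allylic to a free hydroxyl, is left alone.

Step 8
Reactants: 10 (13R)-7β-acetoxy-13,14-epoxy-15-norlabd-8-en-16-ol
Product: 11 (13S)-7β-acetoxy-16-(tert-butyldimethylsilyloxy)-13,14-epoxy-15-norlabd-8-ene
Conditions: TBSCl, imidazole, DMF, 0 → 25 °C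
Reagents that add atoms: tert-butyldimethylsilyl chloride, CC(C)(C)[Si](C)(C)Cl
Why: Standard silylation of the primary alcohol; it marks C16 against C14 for the rest of the route (the descriptor changes only because of the priority rules).

Step 9
Reactants: 11 (13S)-7β-acetoxy-16-(tert-butyldimethylsilyloxy)-13,14-epoxy-15-norlabd-8-ene
Product: 12 (13S)-7β-acetoxy-16-(tert-butyldimethylsilyloxy)-8α,9α;13,14-diepoxy-15-norlabdane
Conditions: dimethyldioxirane, acetone, −20 → 0 °C
Reagents that add atoms: dimethyldioxirane, CC1(C)OO1
Why: Neutral epoxidation of the electron-rich tetrasubstituted alkene; the oxidant should approach from the α face, opposite the axial C10 methyl and the 7β-acetate, and the absence of acid protects the acid-triggerable bis-epoxide.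

Step 10
Reactants: 12 (13S)-7β-acetoxy-16-(tert-butyldimethylsilyloxy)-8α,9α;13,14-diepoxy-15-norlabdane
Product: 15 (13R)-8β-acetoxy-16-(tert-butyldimethylsilyloxy)-9α,13-epoxy-15-norlabdane-7β,14-diol, via 9-oxido acetoxonium ion 13 (not isolated), via spirocyclic acetoxonium ion 14 (not isolated)
Conditions: BF3·OEt2 (2 equiv), CH2Cl2, −78 → −40 °C; then H2O/THF, 0 °C
Reagents that add atoms: water, O
Why: BF3 binds the more basic tetrasubstituted epoxide, and the carbonyl oxygen of the 7β-acetate attacks C8 from the β face, anti to the breaking C8–O bond (trans-diaxial, Fürst–Plattner), giving the cis-fused acetoxonium ion 13 and freeing the 9α oxygen. That oxygen opens the Lewis acid-activated glycidyl ether at its tertiary carbon C13 with inversion, which closes ring C in a 5-exo-tet epoxide opening (14); water then converts the acetoxonium ion through its orthoacid into the axial C8 acetate and the equatorial C7 alcohol. The closest known reaction types are the opening of epoxides by a neighbouring acyloxy group through 1,3-dioxolan-2-ylium ions and the Lewis acid-promoted epoxide-opening cascades of polyepoxides that end at a carbonyl oxygen. C8 is set by inversion of the α-epoxide inside the five-membered participation, C9 keeps the α oxygen of that epoxide, and C13 is set by inversion of the Sharpless epoxide. The step needs attack at C8 and not C9, attack at C13 and not C14, and capture faster than 1,2-shifts: the acetate can reach only C8 and only in the diaxial mode, the oxygen nucleophile prefers the tertiary carbon in the 5-exo mode, and the silyloxymethyl group slows ionisation at C13. If the ring epoxide oxygen attacks C13 first, the epoxonium ion is opened at C8 by the same acetate and the same product results. The orthoacid must collapse with the acyl group on the axial C8 oxygen, which is the stereoelectronically preferred cleavage of a cis-fused 2-hydroxy-1,3-dioxolane on a six-membered ring.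

Step 11
Reactants: 15 (13R)-8β-acetoxy-16-(tert-butyldimethylsilyloxy)-9α,13-epoxy-15-norlabdane-7β,14-diol
Product: 16 (13S)-8β-acetoxy-16-(tert-butyldimethylsilyloxy)-9α,13-epoxy-7-oxo-15-norlabdan-14-al
Conditions: Dess–Martin periodinane (3 equiv), CH2Cl2, 0 → 25 °C
Reagents that add atoms: none
Why: Dess–Martin oxidation of the secondary C7 and primary C14 alcohols under near-neutral conditions; it removes the hydroxyl to which the C8 acetyl could migrate, and the aldehyde has no α-hydrogen, so C13 cannot epimerise.

Step 12
Reactants: 16 (13S)-8β-acetoxy-16-(tert-butyldimethylsilyloxy)-9α,13-epoxy-7-oxo-15-norlabdan-14-al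
Product: 17 (13R)-8β-acetoxy-16-(tert-butyldimethylsilyloxy)-9α,13-epoxylabd-14-yn-7-one
Conditions: dimethyl (1-diazo-2-oxopropyl)phosphonate, K2CO3, MeOH, 0 → 25 °C
Reagents that add atoms: dimethyl (1-diazo-2-oxopropyl)phosphonate, CC(=O)C(=[N+]=[N-])P(=O)(OC)OC
Why: Ohira–Bestmann (Seyferth–Gilbert) homologation of the aldehyde to the terminal alkyne, which adds C15; the hindered C7 ketone should not compete, and the axial tertiary 8β-acetate, shielded by the C10 methyl, should resist K2CO3 in MeOH as tertiary α-acetoxy ketones usually do.

Step 13
Reactants: 17 (13R)-8β-acetoxy-16-(tert-butyldimethylsilyloxy)-9α,13-epoxylabd-14-yn-7-one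
Product: 18 (13R)-8β-acetoxy-9α,13-epoxy-16-hydroxylabd-14-yn-7-one
Conditions: HF·pyridine, pyridine, THF, 0 → 25 °C
Reagents that add atoms: none
Why: Fluoride cleavage of the primary silyl ether; buffered HF·pyridine spares the tertiary acetate, the ketone and the alkyne, and no acid-labile enol ether is present yet.

Step 14
Reactants: 18 (13R)-8β-acetoxy-9α,13-epoxy-16-hydroxylabd-14-yn-7-one
Product: 19 (13R)-8β-acetoxy-9α,13;15,16-diepoxylabd-14-en-7-one (target)
Conditions: Mo(CO)6 (0.3 equiv), Et3N, Et2O, hν [gives (Et3N)Mo(CO)5]; then 18, 25 °C, dark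
Reagents that add atoms: none
Why: Endo cycloisomerisation of a 1-alkyn-4-ol to a 2,3-dihydrofuran through a molybdenum vinylidene (McDonald cycloisomerisation): the terminal alkyne rearranges to the vinylidene, the C16 hydroxyl adds to C15, and protodemetallation gives the C14=C15 enol ether; the triethylamine medium keeps the acid-labile product intact and no stereocentre is touched.

## Compound list

1 | (+)-sclareolide | C[C@@]12CC[C@H]3C(C)(C)CCC[C@]3(C)[C@H]1CC(=O)O2 | starting material
2 | methyl 13,14,15,16-tetranorlabd-8-en-12-oate | COC(=O)CC1=C(C)CC[C@H]2C(C)(C)CCC[C@]12C | intermediate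
3 | methyl 7-oxo-13,14,15,16-tetranorlabd-8-en-12-oate | COC(=O)CC1=C(C)C(=O)C[C@H]2C(C)(C)CCC[C@]12C | intermediate
4 | 13,14,15,16-tetranorlabd-8-ene-7β,12-diol | OCCC1=C(C)[C@@H](O)C[C@H]2C(C)(C)CCC[C@]12C | intermediate
5 | 12-iodo-13,14,15,16-tetranorlabd-8-en-7β-ol | ICCC1=C(C)[C@@H](O)C[C@H]2C(C)(C)CCC[C@]12C | intermediate
6 | 12-iodo-13,14,15,16-tetranorlabd-8-en-7β-yl acetate | ICCC1=C(C)[C@@H](OC(C)=O)C[C@H]2C(C)(C)CCC[C@]12C | intermediate
7 | 2-bromoallyl alcohol | OCC(Br)=C | starting material
8 | (7β-acetoxy-13,14,15,16-tetranorlabd-8-en-12-yl)zinc iodide | I[Zn]CCC1=C(C)[C@@H](OC(C)=O)C[C@H]2C(C)(C)CCC[C@]12C | intermediate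
9 | 7β-acetoxy-15-norlabda-8,13(14)-dien-16-ol | OCC(=C)CCC1=C(C)[C@@H](OC(C)=O)C[C@H]2C(C)(C)CCC[C@]12C | intermediate
10 | (13R)-7β-acetoxy-13,14-epoxy-15-norlabd-8-en-16-ol | OC[C@@]3(CO3)CCC1=C(C)[C@@H](OC(C)=O)C[C@H]2C(C)(C)CCC[C@]12C | intermediate
11 | (13S)-7β-acetoxy-16-(tert-butyldimethylsilyloxy)-13,14-epoxy-15-norlabd-8-ene | CC(C)(C)[Si](C)(C)OC[C@@]3(CO3)CCC1=C(C)[C@@H](OC(C)=O)C[C@H]2C(C)(C)CCC[C@]12C | intermediate
12 | (13S)-7β-acetoxy-16-(tert-butyldimethylsilyloxy)-8α,9α;13,14-diepoxy-15-norlabdane | C[C@]12O[C@@]1(CC[C@@]3(CO[Si](C)(C)C(C)(C)C)CO3)[C@@]4(C)CCCC(C)(C)[C@@H]4C[C@@H]2OC(C)=O | intermediate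
13 | 7β,8β-acetoxonium ion with 9α-O–BF3 and intact side-chain epoxide | C[C+]1O[C@H]2C[C@H]3C(C)(C)CCC[C@]3(C)[C@@](O[B-](F)(F)F)(CC[C@@]4(CO[Si](C)(C)C(C)(C)C)CO4)[C@@]2(C)O1 | intermediate
14 | 7β,8β-acetoxonium ion with closed ring C and 14-O–BF3 | C[C+]1O[C@H]2C[C@H]3C(C)(C)CCC[C@]3(C)[C@@]4(CC[C@@](CO[B-](F)(F)F)(CO[Si](C)(C)C(C)(C)C)O4)[C@@]2(C)O1 | intermediate
15 | (13R)-8β-acetoxy-16-(tert-butyldimethylsilyloxy)-9α,13-epoxy-15-norlabdane-7β,14-diol | CC(=O)O[C@@]1(C)[C@@H](O)C[C@H]2C(C)(C)CCC[C@]2(C)[C@@]12CC[C@@](CO)(CO[Si](C)(C)C(C)(C)C)O2 | intermediate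
16 | (13S)-8β-acetoxy-16-(tert-butyldimethylsilyloxy)-9α,13-epoxy-7-oxo-15-norlabdan-14-al | CC(=O)O[C@@]1(C)C(=O)C[C@H]2C(C)(C)CCC[C@]2(C)[C@@]12CC[C@@](C=O)(CO[Si](C)(C)C(C)(C)C)O2 | intermediate
17 | (13R)-8β-acetoxy-16-(tert-butyldimethylsilyloxy)-9α,13-epoxylabd-14-yn-7-one | CC(=O)O[C@@]1(C)C(=O)C[C@H]2C(C)(C)CCC[C@]2(C)[C@@]12CC[C@@](C#C)(CO[Si](C)(C)C(C)(C)C)O2 | intermediate
18 | (13R)-8β-acetoxy-9α,13-epoxy-16-hydroxylabd-14-yn-7-one | CC(=O)O[C@@]1(C)C(=O)C[C@H]2C(C)(C)CCC[C@]2(C)[C@@]12CC[C@@](C#C)(CO)O2 | intermediate
19 | (13R)-8β-acetoxy-9α,13;15,16-diepoxylabd-14-en-7-one | CC(=O)O[C@@]1(C)C(=O)C[C@H]2C(C)(C)CCC[C@]2(C)[C@@]12CC[C@]1(C=COC1)O2 | target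

## Step count and least certain steps

Total: 14 steps. Longest linear sequence: 14 steps, from 1 to 19; 7 enters as a commercial reactant in step 6.

**Step 10 (key step).** Three things can go wrong. The glycidyl silyl ether may be consumed by a 1,2-hydride shift or by fluoride transfer from boron before the C9 oxygen is released. The tetrasubstituted epoxide may undergo a pinacol-type shift of a C9 or C10 substituent in competition with acetate participation, since both are cationic processes started by the same Lewis acid. The orthoacid may collapse, or the acetyl may later migrate, towards the less hindered C7 oxygen.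
Fallback, from 9 back to 15, keeps the two epoxides apart so that each event is a separate known reaction. The ring alkene of 9 is epoxidised first (mCPBA, NaHCO3, CH2Cl2, −20 °C; the tetrasubstituted alkene reacts before the 1,1-disubstituted one) to give 7β-acetoxy-8α,9α-epoxy-15-norlabd-13(14)-en-16-ol F1. BF3·OEt2 and then water open this single epoxide through the acetoxonium ion to 8β-acetoxy-15-norlabd-13(14)-ene-7β,9α,16-triol F2. Sharpless epoxidation of the allylic alcohol (Ti(OiPr)4, D-(−)-diethyl tartrate, t-BuOOH) gives (13R)-8β-acetoxy-13,14-epoxy-15-norlabdane-7β,9α,16-triol F3. Silylation of the primary alcohol (TBSCl, imidazole) gives (13S)-8β-acetoxy-16-(tert-butyldimethylsilyloxy)-13,14-epoxy-15-norlabdane-7β,9α-diol F4. Camphorsulfonic acid in CH2Cl2 then closes ring C by 5-exo opening at C13 and gives 15.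

**Step 4.** The secondary allylic C7 alcohol may be activated in competition with the primary alcohol, with allylic substitution or elimination, because allylic alkoxyphosphonium ions ionise easily.
Fallback, from 4 back to 6: both hydroxyls are acetylated (Ac2O, pyridine, DMAP) to 13,14,15,16-tetranorlabd-8-ene-7β,12-diyl diacetate F5. The unhindered primary acetate is cleaved selectively (K2CO3, MeOH, 0 °C) to 7β-acetoxy-13,14,15,16-tetranorlabd-8-en-12-ol F6, and iodination (I2, PPh3, imidazole) gives 6.

**Step 6.** The alkylzinc reagent may be protonated by the free hydroxyl of 7, or the alkylpalladium intermediate may undergo β-hydride elimination, faster than coupling. Ionisation of the allylic C7 acetate by zerovalent palladium is a lesser concern.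
Fallback, from 6 and 7 back to 9: 7 is silylated (TBSCl, imidazole) to tert-butyl[(2-bromoprop-2-en-1-yl)oxy]dimethylsilane F7. Negishi coupling of 8 with this aprotic partner gives 7β-acetoxy-16-(tert-butyldimethylsilyloxy)-15-norlabda-8,13(14)-diene F8, and HF·pyridine removes the silyl group to give 9.

**Step 12.** Methanolysis of the tertiary α-keto acetate by carbonate in methanol may compete with a homologation that is slow because the aldehyde is neopentyl.
Fallback, from 16 back to 17: loss of the acetate is accepted. The homologation is run with excess K2CO3 in MeOH until both processes are complete, giving (13R)-9α,13-epoxy-8β-hydroxy-16-(tert-butyldimethylsilyloxy)labd-14-yn-7-one F9. The tertiary α-ketol is then re-acetylated (Ac2O, DMAP, Et3N, 50 °C) to 17.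

**Step 14.** The vinylidene may form slowly at the alkyne on the quaternary carbon, the catalyst may be held by the ketone or the ether oxygens, or the propargylic C13–O9 bond may be lost from the metal intermediate with aromatisation to a furan.
Fallback, from 17 back to 19: the terminal alkyne of 17 is hydroborated with dicyclohexylborane and oxidised (NaBO3) to 8β-acetoxy-16-(tert-butyldimethylsilyloxy)-9α,13-epoxy-7-oxolabdan-15-al F10. HF·pyridine then gives the lactol 8β-acetoxy-9α,13;15,16-diepoxy-15-hydroxylabdan-7-one F11. MsCl and Et3N convert it through its anomeric mesylate F12 into 19 by base-induced elimination, again without acid.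

## Further compounds

F1 | step 10 | 7β-acetoxy-8α,9α-epoxy-15-norlabd-13(14)-en-16-ol | C[C@]12O[C@@]1(CCC(=C)CO)[C@@]4(C)CCCC(C)(C)[C@@H]4C[C@@H]2OC(C)=O
F2 | step 10 | 8β-acetoxy-15-norlabd-13(14)-ene-7β,9α,16-triol | CC(=O)O[C@@]1(C)[C@@H](O)C[C@H]2C(C)(C)CCC[C@]2(C)[C@@]1(O)CCC(=C)CO
F3 | step 10 | (13R)-8β-acetoxy-13,14-epoxy-15-norlabdane-7β,9α,16-triol | CC(=O)O[C@@]1(C)[C@@H](O)C[C@H]2C(C)(C)CCC[C@]2(C)[C@@]1(O)CC[C@@]3(CO)CO3
F4 | step 10 | (13S)-8β-acetoxy-16-(tert-butyldimethylsilyloxy)-13,14-epoxy-15-norlabdane-7β,9α-diol | CC(=O)O[C@@]1(C)[C@@H](O)C[C@H]2C(C)(C)CCC[C@]2(C)[C@@]1(O)CC[C@@]3(CO[Si](C)(C)C(C)(C)C)CO3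
F5 | step 4 | 13,14,15,16-tetranorlabd-8-ene-7β,12-diyl diacetate | CC(=O)OCCC1=C(C)[C@@H](OC(C)=O)C[C@H]2C(C)(C)CCC[C@]12C
F6 | step 4 | 7β-acetoxy-13,14,15,16-tetranorlabd-8-en-12-ol | OCCC1=C(C)[C@@H](OC(C)=O)C[C@H]2C(C)(C)CCC[C@]12C
F7 | step 6 | tert-butyl[(2-bromoprop-2-en-1-yl)oxy]dimethylsilane | C=C(Br)CO[Si](C)(C)C(C)(C)C
F8 | step 6 | 7β-acetoxy-16-(tert-butyldimethylsilyloxy)-15-norlabda-8,13(14)-diene | CC(C)(C)[Si](C)(C)OCC(=C)CCC1=C(C)[C@@H](OC(C)=O)C[C@H]2C(C)(C)CCC[C@]12C
F9 | step 12 | (13R)-9α,13-epoxy-8β-hydroxy-16-(tert-butyldimethylsilyloxy)labd-14-yn-7-one | O[C@@]1(C)C(=O)C[C@H]2C(C)(C)CCC[C@]2(C)[C@@]12CC[C@@](C#C)(CO[Si](C)(C)C(C)(C)C)O2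
F10 | step 14 | 8β-acetoxy-16-(tert-butyldimethylsilyloxy)-9α,13-epoxy-7-oxolabdan-15-al | CC(=O)O[C@@]1(C)C(=O)C[C@H]2C(C)(C)CCC[C@]2(C)[C@@]12CC[C@@](CC=O)(CO[Si](C)(C)C(C)(C)C)O2
F11 | step 14 | 8β-acetoxy-9α,13;15,16-diepoxy-15-hydroxylabdan-7-one | CC(=O)O[C@@]1(C)C(=O)C[C@H]2C(C)(C)CCC[C@]2(C)[C@@]12CC[C@]1(CC(O)OC1)O2
F12 | step 14 | 8β-acetoxy-9α,13;15,16-diepoxy-7-oxolabdan-15-yl methanesulfonate | CC(=O)O[C@@]1(C)C(=O)C[C@H]2C(C)(C)CCC[C@]2(C)[C@@]12CC[C@]1(CC(OS(C)(=O)=O)OC1)O2
A1 | alternative 1 | 9α,13-epoxy-15,16-cyclolabd-8(17)-en-15-one | C=C1CC[C@H]2C(C)(C)CCC[C@]2(C)[C@@]12CCC1(CC(=O)C1)O2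
A2 | alternative 1 | (13R)-9α,13-epoxylabd-8(17)-en-15,16-olide | C=C1CC[C@H]2C(C)(C)CCC[C@]2(C)[C@@]12CC[C@]1(CC(=O)OC1)O2
A3 | alternative 2 | dimethyl (13R)-13-hydroxylabd-7-ene-15,16-dioate | CC1=CC[C@H]2C(C)(C)CCC[C@]2(C)[C@H]1CC[C@](O)(C(=O)OC)CC(=O)OC
A4 | alternative 2 | dimethyl (13R)-9α,13-epoxylabd-7-ene-15,16-dioate | CC1=CC[C@H]2C(C)(C)CCC[C@]2(C)[C@@]12CC[C@](C(=O)OC)(CC(=O)OC)O2
A5 | alternative 3 | methyl 15,17-dinorlabda-8,13(16)-dien-14-oate | C=C(CCC1=CCC[C@H]2C(C)(C)CCC[C@]12C)C(=O)OC
A6 | alternative 3 | methyl 9α,13-epoxy-8α,16-dihydroxy-15,17-dinorlabdan-14-oate | O[C@@H]1CC[C@H]2C(C)(C)CCC[C@]2(C)[C@@]12CC[C@](CO)(C(=O)OC)O2
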